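**Retrosynthetic overview**
1. The two esters are installed last on a 4,6,10-triol core: 4-hydroxybenzoate on O6, then tiglate on O10, which stays silylated until then. No ring-closing metathesis is used.
2. Ring A (five-membered) is closed through the C4–C5 bond by an intramolecular samarium-enolate aldol onto an isopropyl ketone. This sets C4, C5 and the cis ring fusion from C1; C6 follows by chelate-controlled hydride reduction.
3. Ring B (seven-membered) comes from the key step, an enantioselective dirhodium-carbenoid cyclopropanation/divinylcyclopropane Cope sequence (formal [4+3]). It makes the C7–C8 and C1–C10 bonds and sets the quaternary C1 and C10 together.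
4. The partners are a 2-methoxytriene (methyl geranate plus one CH2) and a 4-silyloxy vinyldiazoacetate (ethyl diazoacetate plus silyloxyacetaldehyde). The carbenoid ester carbon becomes the C8 methyl group.
5. Order of ring formation: ring B first, then ring A.

Assumption: positions are cited with daucane numbering (C1 quaternary methyl-bearing fusion carbon, C4 carbinol, C5 fusion CH, C6 aroyloxy CH, C7 CH2, C8=C9 alkene, C10 tigloyloxy CH); β is the face of the C1 methyl group; TBS = tert-butyldimethylsilyl; methyl geranate, ethyl diazoacetate, (TBS-oxy)acetaldehyde, 4-acetoxybenzoyl chloride and tigloyl chloride are taken as commercial.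

**Route**

Step 1
Reactants: 1 methyl geranate [methyl (2E)-3,7-dimethylocta-2,6-dienoate]
Product: 2 (3E)-2-methoxy-4,8-dimethylnona-1,3,7-triene
Conditions: Cp2TiMe2 (2.5 equiv), PhMe, 70 °C, dark; filtration through basic Al2O3
Reagents that add atoms: dimethyltitanocene Cp2TiMe2, C[Ti](C)(C1C=CC=C1)C1C=CC=C1
Why: Petasis methylenation turns the ester C=O into the enol-ether C=CH2 (the new CH2 is C7) and leaves the (E)-trisubstituted alkene untouched, so the geometry that later relays the C1/C10 relationship is secured and no stereocentre is formed.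

Step 2
Reactants: 3 ethyl diazoacetate; 4 (TBS-oxy)acetaldehyde
Product: 5 ethyl 4-(TBS-oxy)-2-diazo-3-hydroxybutanoate (racemic)
Conditions: DBU (10 mol %), MeCN, 23 °C
Reagents that add atoms: none
Why: Base-catalysed aldol-type addition of the diazoacetate carbon to the aldehyde (DBU-catalysed condensation of acyldiazomethanes with aldehydes) keeps the diazo group; the racemic carbinol centre is removed in step 3.

Step 3
Reactants: 5 ethyl 4-(TBS-oxy)-2-diazo-3-hydroxybutanoate
Product: 7 ethyl (3E)-4-(TBS-oxy)-2-diazobut-3-enoate, via dichlorophosphate ester 6 (not isolated)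
Conditions: POCl3 (1.5 equiv), Et3N (4 equiv), CH2Cl2, 0 °C; used at once
Reagents that add atoms: none
Why: Dehydration of a β-hydroxy-α-diazo ester with POCl3/Et3N is the standard entry to vinyldiazoacetates: the diazo carbon assists ionisation of the dichlorophosphate and loss of the proton next to oxygen gives the conjugated (E)-silyl enol ether, the thermodynamically preferred geometry, with no stereocentre left.

Step 4
Reactants: 2 (3E)-2-methoxy-4,8-dimethylnona-1,3,7-triene; 7 ethyl (3E)-4-(TBS-oxy)-2-diazobut-3-enoate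
Product: 9 ethyl (3S,4R)-3-(TBS-oxy)-6-methoxy-4-methyl-4-(4-methylpent-3-en-1-yl)cyclohepta-1,5-diene-1-carboxylate, via cis-divinylcyclopropane 8 (not isolated)
Conditions: Rh2(R-DOSP)4 (dirhodium tetrakis[(R)-N-(4-dodecylbenzenesulfonyl)prolinate], 1 mol %), 2 (1.5 equiv), hexanes, −40 → 23 °C, slow addition of 7; then PhMe, 80 °C
Reagents that add atoms: none
Why: Davies tandem cyclopropanation/Cope rearrangement (formal [4+3] cycloaddition): the donor/acceptor dirhodium carbenoid adds only to the terminal electron-rich enol-ether alkene of 2 with catalyst-controlled face selectivity to give the (1R,2S) cis-divinylcyclopropane, whose boat-shaped Cope rearrangement joins C10 to C1 with the two (E)-substituents (silyloxy group and side chain) cis, which sets C10 (S) and the quaternary C1 (R) in one operation; the closest precedents use the same catalyst class with (E)-4-substituted vinyldiazoacetates and with (E)-4,4-disubstituted dienes carrying a (Z)-methyl group.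

Step 5
Reactants: 9 ethyl (3S,4R)-3-(TBS-oxy)-6-methoxy-4-methyl-4-(4-methylpent-3-en-1-yl)cyclohepta-1,5-diene-1-carboxylate
Product: 11 ethyl (3S,4S)-5-bromo-3-(TBS-oxy)-4-methyl-4-(4-methylpent-3-en-1-yl)-6-oxocyclohept-1-ene-1-carboxylate (C5 epimers), via bromo hemiketal 10 (not isolated)
Conditions: NBS (1.05 equiv), NaHCO3, THF–H2O (5:1), −10 °C
Reagents that add atoms: N-bromosuccinimide, BrN1C(=O)CCC1=O; water, O
Why: Electrophilic bromination of an enol ether in wet solvent (bromohydrin-type α-bromination) is selective for the most electron-rich alkene and gives the α-bromo ketone regiospecifically on the C5 side; the C5 epimer mixture is irrelevant because C5 becomes an enolate carbon in step 8.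

Step 6
Reactants: 11 ethyl (3S,4S)-5-bromo-3-(TBS-oxy)-4-methyl-4-(4-methylpent-3-en-1-yl)-6-oxocyclohept-1-ene-1-carboxylate
Product: 12 ethyl (3S,4S)-5-bromo-3-(TBS-oxy)-4-[2-(3,3-dimethyloxiran-2-yl)ethyl]-4-methyl-6-oxocyclohept-1-ene-1-carboxylate (epimer mixture)
Conditions: mCPBA (1.1 equiv), NaHCO3, CH2Cl2, 0 °C
Reagents that add atoms: 3-chloroperbenzoic acid, OOC(=O)c1cccc(Cl)c1
Why: Prilezhaev epoxidation reacts with the electron-rich trisubstituted side-chain alkene and not with the ester-deactivated ring alkene; the epoxide stereocentre is erased in step 7.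

Step 7
Reactants: 12 ethyl (3S,4S)-5-bromo-3-(TBS-oxy)-4-[2-(3,3-dimethyloxiran-2-yl)ethyl]-4-methyl-6-oxocyclohept-1-ene-1-carboxylate
Product: 13 ethyl (3S,4S)-5-bromo-3-(TBS-oxy)-4-methyl-4-(4-methyl-3-oxopentyl)-6-oxocyclohept-1-ene-1-carboxylate (C5 epimers)
Conditions: BF3·OEt2 (0.3 equiv), CH2Cl2, −78 °C
Reagents that add atoms: none
Why: Meinwald rearrangement: Lewis-acid opening at the tertiary epoxide carbon followed by a 1,2-hydride shift from C4 gives the isopropyl ketone, with no stereocentre formed.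

Step 8
Reactants: 13 ethyl (3S,4S)-5-bromo-3-(TBS-oxy)-4-methyl-4-(4-methyl-3-oxopentyl)-6-oxocyclohept-1-ene-1-carboxylate
Product: 15 ethyl (3R,3aR,8S,8aR)-8-(TBS-oxy)-3-hydroxy-8a-methyl-4-oxo-3-(propan-2-yl)-1,2,3,3a,4,5,8,8a-octahydroazulene-6-carboxylate, via samarium enolate 14 (not isolated)
Conditions: SmI2 (2.5 equiv), THF, −78 °C; then aq. NH4Cl
Reagents that add atoms: none
Why: Samarium-mediated intramolecular Reformatsky-type aldol: SmI2 reduces the C–Br bond to a regiodefined trivalent samarium enolate that adds to the tethered ketone through a chelated transition state, so the new bond at C5 forms on the face of the tether (cis ring fusion, H5 syn to the C1 methyl) and the C4 oxygen is syn to the C6 carbonyl (4-OH α, isopropyl β).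

Step 9
Reactants: 15 ethyl (3R,3aR,8S,8aR)-8-(TBS-oxy)-3-hydroxy-8a-methyl-4-oxo-3-(propan-2-yl)-1,2,3,3a,4,5,8,8a-octahydroazulene-6-carboxylate
Product: 16 (3R,3aS,4R,8S,8aR)-8-(TBS-oxy)-6-(hydroxymethyl)-8a-methyl-3-(propan-2-yl)-1,2,3,3a,4,5,8,8a-octahydroazulene-3,4-diol
Conditions: iBu2AlH (6 equiv), CH2Cl2, −78 → 0 °C; aq. potassium sodium tartrate
Reagents that add atoms: none
Why: Hydride reduction with iBu2AlH converts the ester into the primary allylic alcohol and reduces the ketone, held in an aluminium chelate with the C4 hydroxyl, from the convex β face away from ring A (syn-1,3-diol selectivity known for iBu2AlH with β-hydroxy ketones), which sets C6 as the 6α-alcohol (R).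

Step 10
Reactants: 16 (3R,3aS,4R,8S,8aR)-8-(TBS-oxy)-6-(hydroxymethyl)-8a-methyl-3-(propan-2-yl)-1,2,3,3a,4,5,8,8a-octahydroazulene-3,4-diol
Product: 18 (3R,3aS,4R,8S,8aR)-8-(TBS-oxy)-6,8a-dimethyl-3-(propan-2-yl)-1,2,3,3a,4,5,8,8a-octahydroazulene-3,4-diol, via pyridinium allyl sulfate 17 (not isolated)
Conditions: SO3·pyridine (1.1 equiv), THF, 0 °C; then LiAlH4 (4 equiv), 0 → 23 °C
Reagents that add atoms: none
Why: Corey-type deoxygenation of an allylic alcohol: SO3·pyridine sulfates the unhindered primary allylic hydroxyl in preference to the secondary and tertiary ones and LiAlH4 displaces the allyl sulfate by SN2 hydride delivery, which leaves the C8 methyl group without allylic transposition and touches no stereocentre.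

Step 11
Reactants: 18 (3R,3aS,4R,8S,8aR)-8-(TBS-oxy)-6,8a-dimethyl-3-(propan-2-yl)-1,2,3,3a,4,5,8,8a-octahydroazulene-3,4-diol; 19 4-acetoxybenzoyl chloride
Product: 20 (3R,3aS,4R,8S,8aR)-8-(TBS-oxy)-3-hydroxy-6,8a-dimethyl-3-(propan-2-yl)-1,2,3,3a,4,5,8,8a-octahydroazulen-4-yl 4-acetoxybenzoate
Conditions: Et3N, DMAP (0.2 equiv), CH2Cl2, 0 → 23 °C
Reagents that add atoms: none
Why: DMAP-catalysed acylation (nucleophilic acyl-transfer catalysis) takes place only at the secondary C6 hydroxyl because the C4 hydroxyl is tertiary and O10 is silylated, with retention at C6.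

Step 12
Reactants: 20 (3R,3aS,4R,8S,8aR)-8-(TBS-oxy)-3-hydroxy-6,8a-dimethyl-3-(propan-2-yl)-1,2,3,3a,4,5,8,8a-octahydroazulen-4-yl 4-acetoxybenzoate
Product: 21 (3R,3aS,4R,8S,8aR)-3,8-dihydroxy-6,8a-dimethyl-3-(propan-2-yl)-1,2,3,3a,4,5,8,8a-octahydroazulen-4-yl 4-acetoxybenzoate
Conditions: HF·pyridine, pyridine, THF, 0 → 23 °C
Reagents that add atoms: none
Why: Acidic fluoride desilylation removes the allylic silyl ether while the aryl acetate, the benzoate and the tertiary alcohol are stable under these non-basic conditions.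

Step 13
Reactants: 21 (3R,3aS,4R,8S,8aR)-3,8-dihydroxy-6,8a-dimethyl-3-(propan-2-yl)-1,2,3,3a,4,5,8,8a-octahydroazulen-4-yl 4-acetoxybenzoate; 22 tigloyl chloride [(2E)-2-methylbut-2-enoyl chloride]
Product: 23 (3R,3aS,4R,8S,8aR)-3-hydroxy-6,8a-dimethyl-8-{[(2E)-2-methylbut-2-enoyl]oxy}-3-(propan-2-yl)-1,2,3,3a,4,5,8,8a-octahydroazulen-4-yl 4-acetoxybenzoate
Conditions: DMAP (0.3 equiv), pyridine, CH2Cl2, 40 °C
Reagents that add atoms: none
Why: DMAP-catalysed acylation of the remaining secondary allylic C10 hydroxyl with the acid chloride; the tertiary C4 hydroxyl does not react and the (E)-geometry of the tigloyl group, the stable isomer, is kept.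

Step 14
Reactants: 23 (3R,3aS,4R,8S,8aR)-3-hydroxy-6,8a-dimethyl-8-{[(2E)-2-methylbut-2-enoyl]oxy}-3-(propan-2-yl)-1,2,3,3a,4,5,8,8a-octahydroazulen-4-yl 4-acetoxybenzoate
Product: 24 (3R,3aS,4R,8S,8aR)-3-hydroxy-6,8a-dimethyl-8-{[(2E)-2-methylbut-2-enoyl]oxy}-3-(propan-2-yl)-1,2,3,3a,4,5,8,8a-octahydroazulen-4-yl 4-hydroxybenzoate (target)
Conditions: NH3 (2 M in MeOH), THF, 0 °C
Reagents that add atoms: none
Why: Chemoselective aminolysis of the phenyl acetate, an activated aryl ester far more electrophilic than the alkyl 4-hydroxybenzoate and the conjugated tiglate, frees the phenol and gives the target.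

**Compound list**
1 | methyl geranate, methyl (2E)-3,7-dimethylocta-2,6-dienoate | COC(=O)/C=C(\C)CCC=C(C)C | starting material
2 | (3E)-2-methoxy-4,8-dimethylnona-1,3,7-triene | C=C(OC)/C=C(\C)CCC=C(C)C | intermediate
3 | ethyl diazoacetate | CCOC(=O)C=[N+]=[N-] | starting material
4 | (tert-butyldimethylsilyloxy)acetaldehyde | CC(C)(C)[Si](C)(C)OCC=O | starting material
5 | ethyl 4-[(tert-butyldimethylsilyl)oxy]-2-diazo-3-hydroxybutanoate (racemic) | CCOC(=O)C(=[N+]=[N-])C(O)CO[Si](C)(C)C(C)(C)C | intermediate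
6 | dichlorophosphate ester of 5, ethyl 4-[(tert-butyldimethylsilyl)oxy]-2-diazo-3-[(dichlorophosphoryl)oxy]butanoate | CCOC(=O)C(=[N+]=[N-])C(OP(=O)(Cl)Cl)CO[Si](C)(C)C(C)(C)C | intermediate
7 | ethyl (3E)-4-[(tert-butyldimethylsilyl)oxy]-2-diazobut-3-enoate | CCOC(=O)C(=[N+]=[N-])/C=C/O[Si](C)(C)C(C)(C)C | intermediate
8 | ethyl (1R,2S)-1-{(E)-2-[(tert-butyldimethylsilyl)oxy]ethenyl}-2-[(1E)-2,6-dimethylhepta-1,5-dien-1-yl]-2-methoxycyclopropane-1-carboxylate | CCOC(=O)[C@@]1(/C=C/O[Si](C)(C)C(C)(C)C)C[C@]1(OC)/C=C(\C)CCC=C(C)C | intermediate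
9 | ethyl (3S,4R)-3-[(tert-butyldimethylsilyl)oxy]-6-methoxy-4-methyl-4-(4-methylpent-3-en-1-yl)cyclohepta-1,5-diene-1-carboxylate | CC(C)(C)[Si](C)(C)O[C@H]1C=C(C(=O)OCC)CC(OC)=C[C@@]1(C)CCC=C(C)C | intermediate
10 | ethyl (3S,4S)-5-bromo-3-[(tert-butyldimethylsilyl)oxy]-6-hydroxy-6-methoxy-4-methyl-4-(4-methylpent-3-en-1-yl)cyclohept-1-ene-1-carboxylate (C5/C6 epimers) | CC(C)(C)[Si](C)(C)O[C@H]1C=C(C(=O)OCC)CC(O)(OC)C(Br)[C@@]1(C)CCC=C(C)C | intermediate
11 | ethyl (3S,4S)-5-bromo-3-[(tert-butyldimethylsilyl)oxy]-4-methyl-4-(4-methylpent-3-en-1-yl)-6-oxocyclohept-1-ene-1-carboxylate (C5 epimers) | CC(C)(C)[Si](C)(C)O[C@H]1C=C(C(=O)OCC)CC(=O)C(Br)[C@@]1(C)CCC=C(C)C | intermediate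
12 | ethyl (3S,4S)-5-bromo-3-[(tert-butyldimethylsilyl)oxy]-4-[2-(3,3-dimethyloxiran-2-yl)ethyl]-4-methyl-6-oxocyclohept-1-ene-1-carboxylate (epimers at C5 and oxirane) | CC(C)(C)[Si](C)(C)O[C@H]1C=C(C(=O)OCC)CC(=O)C(Br)[C@@]1(C)CCC2OC2(C)C | intermediate
13 | ethyl (3S,4S)-5-bromo-3-[(tert-butyldimethylsilyl)oxy]-4-methyl-4-(4-methyl-3-oxopentyl)-6-oxocyclohept-1-ene-1-carboxylate (C5 epimers) | CC(C)(C)[Si](C)(C)O[C@H]1C=C(C(=O)OCC)CC(=O)C(Br)[C@@]1(C)CCC(=O)C(C)C | intermediate
14 | ethyl (3S,4R)-3-[(tert-butyldimethylsilyl)oxy]-6-[(diiodosamarium)oxy]-4-methyl-4-(4-methyl-3-oxopentyl)cyclohepta-1,5-diene-1-carboxylate (O–SmI2 enolate) | CC(C)(C)[Si](C)(C)O[C@H]1C=C(C(=O)OCC)CC(O[Sm](I)I)=C[C@@]1(C)CCC(=O)C(C)C | intermediate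
15 | ethyl (3R,3aR,8S,8aR)-8-[(tert-butyldimethylsilyl)oxy]-3-hydroxy-8a-methyl-4-oxo-3-(propan-2-yl)-1,2,3,3a,4,5,8,8a-octahydroazulene-6-carboxylate | CC(C)(C)[Si](C)(C)O[C@H]1C=C(C(=O)OCC)CC(=O)[C@@H]2[C@@]1(C)CC[C@@]2(O)C(C)C | intermediate
16 | (3R,3aS,4R,8S,8aR)-8-[(tert-butyldimethylsilyl)oxy]-6-(hydroxymethyl)-8a-methyl-3-(propan-2-yl)-1,2,3,3a,4,5,8,8a-octahydroazulene-3,4-diol | CC(C)(C)[Si](C)(C)O[C@H]1C=C(CO)C[C@@H](O)[C@@H]2[C@@]1(C)CC[C@@]2(O)C(C)C | intermediate
17 | pyridinium {(3R,3aS,4R,8S,8aR)-8-[(tert-butyldimethylsilyl)oxy]-3,4-dihydroxy-8a-methyl-3-(propan-2-yl)-1,2,3,3a,4,5,8,8a-octahydroazulen-6-yl}methyl sulfate | CC(C)(C)[Si](C)(C)O[C@H]1C=C(COS(=O)(=O)[O-])C[C@@H](O)[C@@H]2[C@@]1(C)CC[C@@]2(O)C(C)C.c1cc[nH+]cc1 | intermediate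
18 | (3R,3aS,4R,8S,8aR)-8-[(tert-butyldimethylsilyl)oxy]-6,8a-dimethyl-3-(propan-2-yl)-1,2,3,3a,4,5,8,8a-octahydroazulene-3,4-diol | CC(C)(C)[Si](C)(C)O[C@H]1C=C(C)C[C@@H](O)[C@@H]2[C@@]1(C)CC[C@@]2(O)C(C)C | intermediate
19 | 4-acetoxybenzoyl chloride | CC(=O)Oc1ccc(cc1)C(Cl)=O | starting material
20 | (3R,3aS,4R,8S,8aR)-8-[(tert-butyldimethylsilyl)oxy]-3-hydroxy-6,8a-dimethyl-3-(propan-2-yl)-1,2,3,3a,4,5,8,8a-octahydroazulen-4-yl 4-acetoxybenzoate | CC(C)(C)[Si](C)(C)O[C@H]1C=C(C)C[C@@H](OC(=O)c2ccc(OC(C)=O)cc2)[C@@H]2[C@@]1(C)CC[C@@]2(O)C(C)C | intermediate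
21 | (3R,3aS,4R,8S,8aR)-3,8-dihydroxy-6,8a-dimethyl-3-(propan-2-yl)-1,2,3,3a,4,5,8,8a-octahydroazulen-4-yl 4-acetoxybenzoate | O[C@H]1C=C(C)C[C@@H](OC(=O)c2ccc(OC(C)=O)cc2)[C@@H]2[C@@]1(C)CC[C@@]2(O)C(C)C | intermediate
22 | tigloyl chloride, (2E)-2-methylbut-2-enoyl chloride | C/C=C(\C)C(Cl)=O | starting material
23 | (3R,3aS,4R,8S,8aR)-3-hydroxy-6,8a-dimethyl-8-{[(2E)-2-methylbut-2-enoyl]oxy}-3-(propan-2-yl)-1,2,3,3a,4,5,8,8a-octahydroazulen-4-yl 4-acetoxybenzoate | C/C=C(\C)C(=O)O[C@H]1C=C(C)C[C@@H](OC(=O)c2ccc(OC(C)=O)cc2)[C@@H]2[C@@]1(C)CC[C@@]2(O)C(C)C | intermediate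
24 | (3R,3aS,4R,8S,8aR)-3-hydroxy-6,8a-dimethyl-8-{[(2E)-2-methylbut-2-enoyl]oxy}-3-(propan-2-yl)-1,2,3,3a,4,5,8,8a-octahydroazulen-4-yl 4-hydroxybenzoate (CNP0273650.13) | C/C=C(\C)C(=O)O[C@H]1C=C(C)C[C@@H](OC(=O)c2ccc(O)cc2)[C@@H]2[C@@]1(C)CC[C@@]2(O)C(C)C | target

**Totals**
Total steps: 14. Longest linear sequence: 13 (steps 2, 3 and 4–14 from ethyl diazoacetate; 12 from methyl geranate).

**Three steps most likely to fail**

Step 4 is the largest risk. The 4-silyloxy vinyldiazoacetate 7 is an untested member of its class and may close to a pyrazole. The push–pull cyclopropane 8 may open to [3+2] or trans-cyclopropane products. The Cope step must build a quaternary centre against a (Z)-methyl group. The sense of induction for Rh2(R-DOSP)4 is assigned only by analogy with its styrene cyclopropanations. The fallback sets out from 3 and 2 and returns at 9 by putting the C10 oxygen in after the cycloaddition. DBU-catalysed addition of 3 to acetaldehyde gives ethyl 2-diazo-3-hydroxybutanoate F1, and POCl3/Et3N dehydration gives the parent ethyl 2-diazobut-3-enoate F2, the best-precedented partner for this reaction. Rh2(R-DOSP)4 with 2 then gives the 10-deoxy cycloheptadiene ester F3. γ-Deprotonation (LiN(iPr)2, THF/HMPA, −78 °C) and α-selenenylation with PhSeCl give the deconjugated α-phenylselanyl ester F4. Oxidation with H2O2/pyridine triggers the allyl selenoxide [2,3]-sigmatropic shift, which returns the alkene to C8=C9 and places the hydroxyl on C10 to give the allylic alcohol F5; the C10 epimers would need separation. TBSOTf/2,6-lutidine converts F5 into 9.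

Step 8 may fail because the samarium enolate must attack a hindered isopropyl ketone to make two adjacent congested centres; simple reduction of the bromide or retro-aldol on work-up are the likely failure modes. The fallback sets out from 13 and returns at 15 by activating the electrophile instead of the nucleophile. Zn dust and Me3SiCl in THF convert 13 into the regiodefined trimethylsilyl enol ether F6, which is isolated. TiCl4 in CH2Cl2 at −78 °C then promotes an intramolecular Mukaiyama aldol onto the ketone, and aqueous work-up gives 15. If C4 comes out epimeric, it can be equilibrated through retro-aldol/aldol.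

Step 10 may fail because the sulfation must distinguish the primary allylic hydroxyl from the C6 and C4 hydroxyls, and the allyl sulfate can be attacked by the C6 oxygen or undergo SN2′ reduction. The fallback sets out from 16 and returns at 18 through an isolated halide. Corey–Kim activation (NCS/Me2S, CH2Cl2, −20 °C) converts only the allylic alcohol into the allylic chloride F7. LiEt3BH in THF at 0 °C then displaces the chloride to give 18.

**Further compounds**
F1 | step 4 | ethyl 2-diazo-3-hydroxybutanoate | CCOC(=O)C(=[N+]=[N-])C(C)O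
F2 | step 4 | ethyl 2-diazobut-3-enoate | CCOC(=O)C(=[N+]=[N-])C=C
F3 | step 4 | ethyl (4S)-6-methoxy-4-methyl-4-(4-methylpent-3-en-1-yl)cyclohepta-1,5-diene-1-carboxylate | C1C=C(C(=O)OCC)CC(OC)=C[C@@]1(C)CCC=C(C)C
F4 | step 4 | ethyl (5S)-3-methoxy-5-methyl-5-(4-methylpent-3-en-1-yl)-1-(phenylselanyl)cyclohepta-3,6-diene-1-carboxylate (C1 epimers) | C1=CC(C(=O)OCC)([Se]c2ccccc2)CC(OC)=C[C@@]1(C)CCC=C(C)C
F5 | step 4 | ethyl (3S,4R)-3-hydroxy-6-methoxy-4-methyl-4-(4-methylpent-3-en-1-yl)cyclohepta-1,5-diene-1-carboxylate | O[C@H]1C=C(C(=O)OCC)CC(OC)=C[C@@]1(C)CCC=C(C)C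
F6 | step 8 | ethyl (3S,4R)-3-[(tert-butyldimethylsilyl)oxy]-4-methyl-4-(4-methyl-3-oxopentyl)-6-[(trimethylsilyl)oxy]cyclohepta-1,5-diene-1-carboxylate | CC(C)(C)[Si](C)(C)O[C@H]1C=C(C(=O)OCC)CC(O[Si](C)(C)C)=C[C@@]1(C)CCC(=O)C(C)C
F7 | step 10 | (3R,3aS,4R,8S,8aR)-8-[(tert-butyldimethylsilyl)oxy]-6-(chloromethyl)-8a-methyl-3-(propan-2-yl)-1,2,3,3a,4,5,8,8a-octahydroazulene-3,4-diol | CC(C)(C)[Si](C)(C)O[C@H]1C=C(CCl)C[C@@H](O)[C@@H]2[C@@]1(C)CC[C@@]2(O)C(C)C
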